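The bicyclo[2.2.2]octene of yunnaneic acid C is treated as a shikimate ring carrying a two-carbon bridge: the six-membered ring C7–C1–C2–C3–C4–C8 (C1/C4 bridgeheads, C2/C3 ketones, C7 bearing CO2H, C8 the aryl) holds shikimic acid's carboxyl and two of its oxygens. Cutting C1–C6 and C4–C5 leaves a cyclohexa-1,5-diene ester whose O2 carries an acrylate. One intramolecular Diels–Alder reaction of this 3-epi-shikimate dienyl acrylate (tert-butyl ester, O3 silylated) closes the bicycle and a C9–O2 γ-lactone, sets both bridgeheads in the required absolute sense and places the side-chain carbon C9 on C6, next to C1.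

Key step: step 8

Numbering: compounds 1–9 keep shikimate numbering. Bicyclic compounds use C1, C4 bridgeheads; C2 (on C1) and C3 (on C4) the oxygenated carbons; C5=C6 the alkene bridge (C6 on C1, carrying side-chain carbons C9–C10–C11); C7 (on C1) bears the carboxyl; C8 (on C4) bears the aryl. A substituent on a two-carbon bridge is called syn to the bridge toward which it points.

Remark on protecting groups: the C7 carboxyl travels as a tert-butyl ester and both catechols as acid-labile ethers. This lets the lactone be reduced beside the ester and lets one acidolysis end the synthesis; methyl esters or methyl ethers could not be removed in the presence of the side-chain ester links.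

Assumption: 5-bromo-2,2-dimethyl-1,3-benzodioxole is taken as a catalogue compound (otherwise one step from 4-bromocatechol); the target is treated as the free 2,3-dione, its reversible hydrate not being a separate compound.

Step 1
Reactants: 1 (−)-shikimic acid
Product: 2 tert-butyl shikimate
Conditions: O-tert-butyl-N,N′-diisopropylisourea (3 equiv), THF, 45 °C
Reagents that add atoms: O-tert-butyl-N,N′-diisopropylisourea, CC(C)NC(=NC(C)C)OC(C)(C)C
Why: O-alkylation of the carboxylic acid by the protonated isourea (isourea esterification) should give the tert-butyl ester while the three alcohols, which are not acidic enough to activate the reagent, stay free.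

Step 2
Reactants: 2 tert-butyl shikimate
Product: 3 tert-butyl 3,4-O-isopropylideneshikimate
Conditions: 2,2-dimethoxypropane, CSA (cat.), acetone, rt
Reagents that add atoms: 2,2-dimethoxypropane, COC(C)(C)OC
Why: Acid-catalysed transketalisation should engage only the cis-3,4-diol as a five-membered acetonide and leave the trans-disposed O5 free.

Step 3
Reactants: 3 tert-butyl 3,4-O-isopropylideneshikimate
Product: 4 tert-butyl 3,4-O-isopropylidene-5-O-mesylshikimate
Conditions: MsCl, Et3N, CH2Cl2, 0 °C
Reagents that add atoms: methanesulfonyl chloride, CS(=O)(=O)Cl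
Why: Sulfonylation of the only free alcohol installs the leaving group for the later elimination without breaking the C5–O bond.

Step 4
Reactants: 4 tert-butyl 3,4-O-isopropylidene-5-O-mesylshikimate
Product: 5 tert-butyl 5-O-mesylshikimate (3,4-diol, shikimate configuration)
Conditions: AcOH–H2O (4:1), 50 °C
Reagents that add atoms: none
Why: Mild aqueous acid hydrolysis of the ketal should free O3 and O4 while the tert-butyl ester and the secondary mesylate survive.

Step 5
Reactants: 5 tert-butyl 5-O-mesylshikimate; 6 acrylic acid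
Product: 7 tert-butyl 3-O-acryloyl-5-O-mesyl-3-epi-shikimate
Conditions: PPh3, DIAD, THF, 0 °C to rt
Reagents that add atoms: none
Why: In this Mitsunobu esterification the oxyphosphonium should form at the allylic, less hindered O3 and be displaced by acrylate in an SN2 step, which inverts C3 and leaves the doubly flanked O4 untouched.

Step 6
Reactants: 7 tert-butyl 3-O-acryloyl-5-O-mesyl-3-epi-shikimate
Product: 8 tert-butyl 3-O-acryloyl-4-O-(tert-butyldimethylsilyl)-5-O-mesyl-3-epi-shikimate
Conditions: TBSOTf (1.2 equiv), 2,6-lutidine, CH2Cl2, −78 to −20 °C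
Reagents that add atoms: tert-butyldimethylsilyl triflate, CC(C)(C)[Si](C)(C)OS(=O)(=O)C(F)(F)F
Why: Silylation with a silyl triflate and a hindered pyridine base should cap the hindered O4 at low temperature, too fast for acyl migration or attack on the tert-butyl ester.

Step 7
Reactants: 8 tert-butyl 3-O-acryloyl-4-O-(tert-butyldimethylsilyl)-5-O-mesyl-3-epi-shikimate
Product: 9 dienyl acrylate, tert-butyl (3S,4S)-3-(acryloyloxy)-4-(tert-butyldimethylsilyloxy)cyclohexa-1,5-diene-1-carboxylate
Conditions: DBU (2 equiv), toluene, rt to 45 °C; rapid filtration through buffered silica, used at once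
Reagents that add atoms: none
Why: Amidine-mediated E2 elimination should remove the allylic H6 anti to the axial C5 mesylate (all-trans substituents can go triaxial) and give the ring diene, with C3 and C4 untouched.

Step 8
Reactants: 9 dienyl acrylate
Product: 10 lactone enoate (tert-butyl C7=C8 enoate; γ-lactone C9(=O)–O–C2 with C9 on C6; OTBS on C3 syn to the C7=C8 bridge)
Conditions: toluene (0.01 M), BHT (10 mol%), propylene oxide (5 equiv), 105 °C, sealed vessel, dark
Reagents that add atoms: none
Why: This is a concerted thermal [4+2] cycloaddition in which the ring diene C1=C7–C8=C4 is the 4π partner and the acrylate held on O2 the 2π partner; the closest known reaction type is the intramolecular Diels–Alder reaction of acrylates of cyclohexa-2,4-dienols, which gives lactone-bridged bicyclo[2.2.2]octenes. The carbocycle closes in the bridged mode by suprafacial bond formation at the diene termini (C1–C6 and C4–C5), and the five-membered lactone O2–C9–C6–C1–C2 closes at the same time in the fused mode of a three-atom tether, which lets C6 reach only C1. C1 and C4 are set by the diene face that is attacked, which must be the face carrying O2, so the inverted C2 carbinol fixes their absolute configuration; C6 is set by the tether, which keeps C9 on the side of the C2–C3 bridge. The step needs regioselectivity (C9 next to C1) and facial selectivity, and the ester tether enforces both, while the trans OTBS group on C3 lies on the far face and ends up over the C7=C8 enoate. It must also outrun syn-loss of acrylic acid across C2–C3 (aromatisation) and radical polymerisation, hence the high dilution, the acid scavenger and BHT.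

Step 9
Reactants: 10 lactone enoate; 11 5-bromo-2,2-dimethyl-1,3-benzodioxole
Product: 15 cis aryl ester (aryl on C8 plus CO2tBu on C7 both syn to the C5–C6 bridge), via arylmagnesium bromide 12 (not isolated), via bromomagnesium diarylcuprate 13 (not isolated), via silyl ketene acetal 14 (not isolated)
Conditions: 11 (3.0 equiv), Mg, THF, rt; CuBr·SMe2 (1.5 equiv), −40 °C; then 10, Me3SiCl (3 equiv), −78 to −30 °C; aq NH4Cl
Reagents that add atoms: none
Why: Silyl-chloride-accelerated conjugate addition of a Gilman-type diarylcuprate should deliver the aryl group to C8 from the face looking at the C5–C6 bridge because the OTBS group on C3 covers the other face, and protonation of the ketene acetal at C7 anti to the new aryl should give the cis ester.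

Step 10
Reactants: 15 cis aryl ester
Product: 16 trans aryl ester (C7 epimer; CO2tBu syn to the C2–C3 bridge)
Conditions: KOtBu (0.3 equiv), tBuOH–THF (1:1), rt to 40 °C; AcOH quench
Reagents that add atoms: none
Why: Alkoxide-mediated enolisation (base-catalysed epimerisation) should equilibrate C7 to the trans arrangement, which relieves the eclipsing of ester and aryl on the rigid bridge, while C6 cannot epimerise because its lactone enolate would violate Bredt's rule.

Step 11
Reactants: 16 trans aryl ester
Product: 17 diol (C9 primary alcohol on C6; secondary alcohol on C2)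
Conditions: LiBH4, THF, 0 °C to rt
Reagents that add atoms: none
Why: Borohydride reduction should open the strained γ-lactone to the 1,4-diol chemoselectively, the hindered tert-butyl ester being inert to LiBH4 under these conditions.

Step 12
Reactants: 17 diol
Product: 18 keto aldehyde (C2 ketone; C9 aldehyde on C6)
Conditions: (COCl)2, DMSO, CH2Cl2, −78 °C; Et3N, −78 to 0 °C
Reagents that add atoms: none
Why: In the Swern oxidation both alcohols become alkoxysulfonium salts before the base is added, so aldehyde and ketone should form together and no lactol, and hence no lactone, can arise.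

Step 13
Reactants: 18 keto aldehyde
Product: 20 keto enal (C5=C6 alkene carrying the C9 aldehyde on C6), via C6-phenylselanyl aldehyde 19 (not isolated)
Conditions: N-(phenylselanyl)phthalimide, L-prolinamide (20 mol%), CH2Cl2, rt; then NaIO4, NaHCO3, THF–H2O, 0 °C to rt
Reagents that add atoms: none
Why: Enamine-mediated α-selenenylation is selective for the aldehyde over ketone and ester, and the selenoxide should then undergo syn-elimination with the only non-bridgehead β-hydrogen (on C5), which the eclipsed bicyclic frame presents syn-periplanar.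

Step 14
Reactants: 21 danshensu
Product: 22 4-methoxybenzyl (R)-3-[3,4-bis(4-methoxybenzyloxy)phenyl]-2-hydroxypropanoate
Conditions: PMBCl (3.3 equiv), K2CO3, Bu4NI (cat.), degassed DMF, rt to 40 °C, argon
Reagents that add atoms: 4-methoxybenzyl chloride, COc1ccc(CCl)cc1
Why: Williamson-type O-alkylation with a carbonate base should take the carboxylate and both phenols but not the far less acidic secondary alcohol, and the stereocenter is not involved.

Step 15
Reactants: 22 protected danshensu; 23 diethylphosphonoacetic acid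
Product: 24 phosphonate (diethylphosphonoacetate of the secondary alcohol of 22)
Conditions: DCC, DMAP (cat.), CH2Cl2, 0 °C to rt
Reagents that add atoms: none
Why: Steglich esterification acylates the free secondary alcohol with retention because its C–O bond is never broken.

Step 16
Reactants: 20 keto enal; 24 phosphonate
Product: 25 protected dienoate ((E)-C9=C10, C11 esterified by the lactate oxygen; C2 ketone; C3–OTBS)
Conditions: LiCl, iPr2NEt, MeCN, 0 °C to rt
Reagents that add atoms: none
Why: Horner–Wadsworth–Emmons olefination under Masamune–Roush conditions should react only at the aldehyde and give the E-alkene, with a base too weak to racemise the lactate center or epimerise C7.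

Step 17
Reactants: 25 protected dienoate
Product: 26 ketol (C3–OH next to the C2 ketone)
Conditions: HF·pyridine, pyridine, THF, 0 °C to rt
Reagents that add atoms: none
Why: Buffered fluoride desilylation should cleave the secondary silyl ether and leave the PMB ethers, the catechol acetonide and all esters intact.

Step 18
Reactants: 26 ketol
Product: 27 protected dione (C2, C3 diketone)
Conditions: Dess–Martin periodinane, NaHCO3, CH2Cl2, rt, dark
Reagents that add atoms: none
Why: Dess–Martin oxidation of an α-hydroxy ketone should give the 1,2-dione, which is configurationally safe because both α-carbons are bridgeheads and cannot enolise.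

Step 19
Reactants: 27 protected dione
Product: 28 yunnaneic acid C
Conditions: TFA–anisole–H2O (90:5:5), 0 °C to rt, argon, dark
Reagents that add atoms: none
Why: Acidolysis (SN1/E1 cleavage of the tert-butyl and 4-methoxybenzyl groups, hydrolysis of the catechol ketal) should free both acids and all four phenols in one operation, with anisole trapping the benzyl cations and no ester link, alkene or stereocenter affected.

Compound list
1 | (−)-shikimic acid | O=C(O)C1=C[C@@H](O)[C@@H](O)[C@H](O)C1 | starting material
2 | tert-butyl shikimate | CC(C)(C)OC(=O)C1=C[C@@H](O)[C@@H](O)[C@H](O)C1 | intermediate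
3 | tert-butyl 3,4-O-isopropylideneshikimate | CC(C)(C)OC(=O)C1=C[C@H]2OC(C)(C)O[C@H]2[C@H](O)C1 | intermediate
4 | tert-butyl 3,4-O-isopropylidene-5-O-mesylshikimate | CC(C)(C)OC(=O)C1=C[C@H]2OC(C)(C)O[C@H]2[C@H](OS(C)(=O)=O)C1 | intermediate
5 | tert-butyl 5-O-mesylshikimate | CC(C)(C)OC(=O)C1=C[C@@H](O)[C@@H](O)[C@H](OS(C)(=O)=O)C1 | intermediate
6 | acrylic acid | C=CC(=O)O | starting material
7 | tert-butyl 3-O-acryloyl-5-O-mesyl-3-epi-shikimate | CC(C)(C)OC(=O)C1=C[C@H](OC(=O)C=C)[C@@H](O)[C@H](OS(C)(=O)=O)C1 | intermediate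
8 | tert-butyl 3-O-acryloyl-4-O-(tert-butyldimethylsilyl)-5-O-mesyl-3-epi-shikimate | CC(C)(C)OC(=O)C1=C[C@H](OC(=O)C=C)[C@@H](O[Si](C)(C)C(C)(C)C)[C@H](OS(C)(=O)=O)C1 | intermediate
9 | dienyl acrylate, tert-butyl (3S,4S)-3-(acryloyloxy)-4-(tert-butyldimethylsilyloxy)cyclohexa-1,5-diene-1-carboxylate | CC(C)(C)OC(=O)C1=C[C@H](OC(=O)C=C)[C@@H](O[Si](C)(C)C(C)(C)C)C=C1 | intermediate
10 | lactone enoate: tert-butyl C7=C8 enoate, γ-lactone C9(=O)–O–C2 with C9 on C6, OTBS on C3 syn to the C7=C8 bridge | O=C1O[C@@H]2[C@@H](O[Si](C)(C)C(C)(C)C)[C@@H]3C[C@H]1[C@H]2C(C(=O)OC(C)(C)C)=C3 | intermediate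
11 | 5-bromo-2,2-dimethyl-1,3-benzodioxole | CC1(C)Oc2ccc(Br)cc2O1 | starting material
12 | (2,2-dimethyl-1,3-benzodioxol-5-yl)magnesium bromide | CC1(C)Oc2ccc([Mg]Br)cc2O1 | intermediate
13 | bromomagnesium bis(2,2-dimethyl-1,3-benzodioxol-5-yl)cuprate | CC1(C)Oc2ccc([Cu-]c3ccc4OC(C)(C)Oc4c3)cc2O1.[Mg+]Br | intermediate
14 | silyl ketene acetal of the C8-arylated ester (C7=C(OSiMe3)OtBu) | O=C1O[C@@H]2[C@@H](O[Si](C)(C)C(C)(C)C)[C@@H]3C[C@H]1[C@H]2C(=C(O[Si](C)(C)C)OC(C)(C)C)[C@H]3c4ccc5OC(C)(C)Oc5c4 | intermediate
15 | cis aryl ester: aryl on C8 and CO2tBu on C7 both syn to the C5–C6 bridge, lactone and OTBS as in 10 | O=C1O[C@@H]2[C@@H](O[Si](C)(C)C(C)(C)C)[C@@H]3C[C@H]1[C@H]2[C@@H](C(=O)OC(C)(C)C)[C@H]3c4ccc5OC(C)(C)Oc5c4 | intermediate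
16 | trans aryl ester: aryl on C8 syn to the C5–C6 bridge, CO2tBu on C7 syn to the C2–C3 bridge | O=C1O[C@@H]2[C@@H](O[Si](C)(C)C(C)(C)C)[C@@H]3C[C@H]1[C@H]2[C@H](C(=O)OC(C)(C)C)[C@H]3c4ccc5OC(C)(C)Oc5c4 | intermediate
17 | diol: CH2OH (C9) on C6 syn to the C2–C3 bridge, OH on C2 syn to the C5–C6 bridge | OC[C@H]1C[C@H]2[C@H](O[Si](C)(C)C(C)(C)C)[C@@H](O)[C@@H]1[C@H](C(=O)OC(C)(C)C)[C@H]2c3ccc4OC(C)(C)Oc4c3 | intermediate
18 | keto aldehyde: C2 ketone, C9 aldehyde on C6 | O=C[C@H]1C[C@H]2[C@H](O[Si](C)(C)C(C)(C)C)C(=O)[C@@H]1[C@H](C(=O)OC(C)(C)C)[C@H]2c3ccc4OC(C)(C)Oc4c3 | intermediate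
19 | C6-phenylselanyl aldehyde (C6 epimers) | O=CC1([Se]c5ccccc5)C[C@H]2[C@H](O[Si](C)(C)C(C)(C)C)C(=O)[C@@H]1[C@H](C(=O)OC(C)(C)C)[C@H]2c3ccc4OC(C)(C)Oc4c3 | intermediate
20 | keto enal: C5=C6 with the C9 aldehyde on C6, C2 ketone, C3–OTBS | O=CC1=C[C@H]2[C@H](O[Si](C)(C)C(C)(C)C)C(=O)[C@@H]1[C@H](C(=O)OC(C)(C)C)[C@H]2c3ccc4OC(C)(C)Oc4c3 | intermediate
21 | danshensu, (R)-3-(3,4-dihydroxyphenyl)lactic acid | O[C@H](Cc1ccc(O)c(O)c1)C(=O)O | starting material
22 | 4-methoxybenzyl (R)-3-[3,4-bis(4-methoxybenzyloxy)phenyl]-2-hydroxypropanoate | O[C@H](Cc1ccc(OCc2ccc(OC)cc2)c(OCc3ccc(OC)cc3)c1)C(=O)OCc4ccc(OC)cc4 | intermediate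
23 | diethylphosphonoacetic acid | CCOP(=O)(CC(=O)O)OCC | starting material
24 | phosphonate: 22 acylated on its secondary oxygen by diethylphosphonoacetyl | CCOP(=O)(OCC)CC(=O)O[C@H](Cc1ccc(OCc2ccc(OC)cc2)c(OCc3ccc(OC)cc3)c1)C(=O)OCc4ccc(OC)cc4 | intermediate
25 | protected dienoate with C2 ketone and C3–OTBS | O=C(/C=C/C1=C[C@H]2[C@H](O[Si](C)(C)C(C)(C)C)C(=O)[C@@H]1[C@H](C(=O)OC(C)(C)C)[C@H]2c3ccc4OC(C)(C)Oc4c3)O[C@H](Cc5ccc(OCc6ccc(OC)cc6)c(OCc7ccc(OC)cc7)c5)C(=O)OCc8ccc(OC)cc8 | intermediate
26 | ketol: C3–OH, C2 ketone, otherwise as 25 | O=C(/C=C/C1=C[C@H]2[C@H](O)C(=O)[C@@H]1[C@H](C(=O)OC(C)(C)C)[C@H]2c3ccc4OC(C)(C)Oc4c3)O[C@H](Cc5ccc(OCc6ccc(OC)cc6)c(OCc7ccc(OC)cc7)c5)C(=O)OCc8ccc(OC)cc8 | intermediate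
27 | protected dione: tert-butyl ester, catechol acetonide, three PMB groups | O=C(/C=C/C1=C[C@H]2C(=O)C(=O)[C@@H]1[C@H](C(=O)OC(C)(C)C)[C@H]2c3ccc4OC(C)(C)Oc4c3)O[C@H](Cc5ccc(OCc6ccc(OC)cc6)c(OCc7ccc(OC)cc7)c5)C(=O)OCc8ccc(OC)cc8 | intermediate
28 | yunnaneic acid C | O=C(/C=C/C1=C[C@H]2C(=O)C(=O)[C@@H]1[C@H](C(=O)O)[C@H]2c1ccc(O)c(O)c1)O[C@H](Cc1ccc(O)c(O)c1)C(=O)O | target

Total step count: 19 (steps 1–13 and 16–19 on the main line, steps 14–15 on the side-chain fragment). Longest linear sequence: 17 steps from (−)-shikimic acid.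

Steps most likely to fail

1. Step 8. Thermal syn-loss of acrylic acid across C2–C3 (aromatisation of the diene) or polymerisation of the acrylate may outpace the cycloaddition. Fallback, setting out from 5 and returning at 10: Mitsunobu esterification of 5 with commercial 2-chloroacrylic acid gives tert-butyl 3-O-(2-chloroacryloyl)-5-O-mesyl-3-epi-shikimate F1. Silylation as in step 6 gives its 4-O-TBS ether F2, and DBU elimination as in step 7 gives the dienyl 2-chloroacrylate F3. The α-chloro substituent lowers the LUMO of the dienophile, so cycloaddition is expected at a distinctly lower temperature and should give the C6-chloro lactone F4. Radical dechlorination (Bu3SnH, AIBN, toluene, 80 °C), which needs only a pyramidal C6 radical and no enolate, then returns to 10.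

2. Step 9. The cuprate may add sluggishly to the hindered trisubstituted enoate, attack the lactone carbonyl, or show poor facial discrimination. Fallback, setting out from 10 and returning at 15: Grignard reagent 12 is quenched with B(OMe)3 and hydrolysed to (2,2-dimethyl-1,3-benzodioxol-5-yl)boronic acid F5. A Hayashi–Miyaura conjugate addition ([Rh(OH)(cod)]2, dioxane–H2O, 60 °C) then adds the aryl group to C8 by insertion of an aryl–rhodium species, a catalytic pathway that tolerates the lactone. The same OTBS shielding applies, and any 16 formed directly is carried into step 10 together with 15.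

3. Step 5. Regiocontrol between O3 and O4 may be incomplete, or the cis-diol may stall as a cyclic phosphorane, giving mixtures or C4 esters. Fallback, setting out from 5 and returning at 7: SOCl2 and Et3N convert the cis-diol into the 3,4-cyclic sulfite F6. CsO2CCH=CH2 (from 6 and Cs2CO3, DMF, rt to 50 °C) opens it by SN2 attack at the allylic C3 with inversion. Dilute aqueous acid then hydrolyses the C4 sulfite monoester to give 7.

Further compounds
F1 | step 8 | tert-butyl 3-O-(2-chloroacryloyl)-5-O-mesyl-3-epi-shikimate | CC(C)(C)OC(=O)C1=C[C@H](OC(=O)C(Cl)=C)[C@@H](O)[C@H](OS(C)(=O)=O)C1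
F2 | step 8 | tert-butyl 3-O-(2-chloroacryloyl)-4-O-(tert-butyldimethylsilyl)-5-O-mesyl-3-epi-shikimate | CC(C)(C)OC(=O)C1=C[C@H](OC(=O)C(Cl)=C)[C@@H](O[Si](C)(C)C(C)(C)C)[C@H](OS(C)(=O)=O)C1
F3 | step 8 | tert-butyl (3S,4S)-3-(2-chloroacryloyloxy)-4-(tert-butyldimethylsilyloxy)cyclohexa-1,5-diene-1-carboxylate | CC(C)(C)OC(=O)C1=C[C@H](OC(=O)C(Cl)=C)[C@@H](O[Si](C)(C)C(C)(C)C)C=C1
F4 | step 8 | C6-chloro lactone enoate (10 with Cl on C6, syn to the C7=C8 bridge) | O=C1O[C@@H]2[C@@H](O[Si](C)(C)C(C)(C)C)[C@@H]3C[C@@]1(Cl)[C@H]2C(C(=O)OC(C)(C)C)=C3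
F5 | step 9 | (2,2-dimethyl-1,3-benzodioxol-5-yl)boronic acid | CC1(C)Oc2ccc(B(O)O)cc2O1
F6 | step 5 | tert-butyl 5-O-mesylshikimate 3,4-cyclic sulfite (sulfur epimers) | CC(C)(C)OC(=O)C1=C[C@H]2OS(=O)O[C@H]2[C@H](OS(C)(=O)=O)C1
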